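Count what is left.

    gas phase ⇌ dissolved gas, rate k1*(csat - [dissolved gas]) (k1 = 0.17 s⁻¹, csat = 28 mM)
    starting material + dissolved gas → target (k2 = 0.50 M⁻¹ s⁻¹)
    starting material ⇌ dormant form (K3 = 0.87, k3 = 0.041 s⁻¹)
    solid substrate ⇌ starting material, rate k4*(cs4 - [starting material]) while solid is left; crystals form when [starting material] > cs4 (cs4 = 29 mM, k4 = 0.17 s⁻¹)
    target ⇌ isomer of the product (K5 = 0.33, k5 = 0.042 s⁻¹)

solid substrate 0.050 M; gas phase 28 mM (held); time 2.5 min

* the target standing at 2.5 min, as a percentage of the solid substrate charged
* the change that raises the amount of target at 2.5 min, in percent of the solid substrate charged most ("none" if none brings more than 2 percentage points) (gamma / theta / beta / alpha / none)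
* amount of target at 2.5 min, in percent of the solid substrate charged, after theta

- gamma: doubling the saturation concentration of gas phase, all else as stated
- theta: doubling the dissolution coefficient of step 4, all else as stated
- beta: doubling the transfer coefficient of step 1, all else as stated
- alpha: doubling the solubility in step 4, all else as stated

I follow the fraction of the charge still unreacted, whether solid, free or dormant, and not the fraction made. Gas crosses faster than the reaction uses it, so I hold dissolved gas at saturation. The exchange with the dormant form relaxes in 0.131 min, far shorter than the run, so I take 0.535 of the dissolved pool as free starting material. The pool then drains pseudo-first-order at its drain rate, the product of the rate constant of the reaction, the saturation concentration and the free share, 0.449 min⁻¹. I charge a late start of 0.267 min, which is the charge over the dissolving rate into an empty solution, plus one gas transfer time. So 36.7 % is left at 2.5 min. Target keeps 0.752 of what was made, since its exchange with the isomer of the product relaxes in 0.0682 min, shorter than the run, and that gives 47.6 %.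

Now the settings, one after the other. Gamma doubles the saturation concentration of the gas, so it doubles the drain rate and gains 17 percentage points. Theta doubles the dissolution coefficient and alpha doubles the solubility, so each halves the dissolving part of the late start, which leaves less unreacted and gains 1 point, and that puts theta at 48.6 %. Beta doubles the transfer coefficient, so it halves the gas part of the late start and gains 0.6 points.

The forecast says 46 %, gamma and 47 %, on the ground that “doubling the gas saturation nearly doubles the rate-limiting step”. Both its target figures stand below mine, and it picks the same change.

The flask gives 47.1 % and gamma, with 47.7 % after theta; the gains are 17 points for gamma, 0.53 points for theta, 1 point for beta and 1.1 points for alpha. At 0.449 min⁻¹, 37.8 % stands left in the flask, and the neighbour read at 1.0 min should keep 72.0 % and holds 69.2 %. In the flask, dissolving ran first, with 34.9 % still solid at 0.250 min and 0 % at 1.25 min. The reaction with dissolved gas ran on through the whole time, and at 2.50 min the flask holds 47.1 % as target and 15.0 % as isomer of the product.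

The constants were chosen freely; no experiment stands behind them.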